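The numbers in the tables were computed from invented constants.

A bench chemist reads a slurry by one rule of thumb: while solid lies in the flask, the solution does not feel the charge, so at the same time after the start its level in molar stays put and its percentage scales as one over the charge.

| flask | solid substrate | remark | time |
|---|---|---|---|
| eta | 1.5 M | run made earlier |  |
| flask | 3.0 M |  | 50 min |

eta run (percent of the solid substrate charged)

| time / min | target / % | starting material / % |
|---|---|---|
| 5.00 | 0.3 | 8.4 |
| 8.00 | 0 | 11.7 |
| 12.0 | 0.6 | 17.1 |
| 15.0 | 1.4 | 19.6 |
| 25.0 | 2.4 | 26.6 |
| 40.0 | 6.1 | 33.2 |
| 60.0 | 11.0 | 31.2 |

(scatter of a reading: 0.5 percentage points)

- what was read earlier has a scatter of 0.5 percentage points, one standard deviation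
- at the start none of the solid substrate is in solution
- what has only dissolved of solid substrate counts as not reacted
- starting material means what is dissolved; the solid is not counted in it
- a reading or a percentage of target counts all its forms, free or not
- the reaction counts as stopped when no species that holds the solid substrate changes by six tenths of a point or more over the second half of the time

* at 50 min, what has stopped the reaction, if anything has (for what has run out or reacted, a solid counts together with what of it has only dissolved) (forward and back rates have come level / all of the solid substrate has reacted / it is still moving)
* target at 50 min, in percent of the solid substrate charged
* starting material at 50 min, in percent of the solid substrate charged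
* amount of target if the flask were left three thousand times as long, in percent of the solid substrate charged

Take the first eta reading as the pace of dissolving, 0.0252 M min⁻¹. The eta reading of 33.2% at 40.0 min then becomes 16.6% in this flask, and I take that as its level at the asked time too. The border of the rule is a ratio, charge over pace. For the eta run it gives 59.5 min, just before its last reading, where the reading of starting material stands below the one before. For this flask it gives 119 min, later than the asked time, so you expect solid still present and about 42.0% dissolved.

Now follow one molecule. If the eta charge had all dissolved by 60.0 min, then 68.8% had left the starting material, and 11.0% stood as target. That is the target share, a selectivity: points of target per point gone from dissolved starting material, here 16.0%. Carrying that eta share over unchanged, my reckoning for this flask at the asked time is 4.06% of target, and in the long run something near 16.0%.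

The forecast says it is still moving, target 4.7%, starting material 16.8%, and 100% in the long run: “Long term, about 100% unless an unseen equilibrium intervenes.”

The flask gives it is still moving, target 4.16%, starting material 17.8%, and 25.0% in the long run.

    intermediate A → target (k = 0.00960 min⁻¹)
    crystals ⇌ target, rate k2*(cs2 - [target]) while solid is left; crystals form when [target] > cs2 (solubility = 1.90 M, k = 2.70 min⁻¹)
    starting material ⇌ intermediate A (K = 0.840, k = 0.320 min⁻¹)
    solid substrate ⇌ starting material, rate k4*(cs4 - [starting material]) while solid is left; crystals form when [starting material] > cs4 (solubility = 1.10 M, k = 0.0390 min⁻¹)
    2 starting material → self-condensation product (k = 0.00680 L mol⁻¹ min⁻¹)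
    intermediate A → intermediate B (k = 0.0210 min⁻¹)
    intermediate B ⇌ intermediate D (K = 0.390, k = 0.310 min⁻¹)
    intermediate C ⇌ intermediate E (K = 29.0, k = 0.0150 min⁻¹)
    intermediate B → intermediate C (k = 0.0520 min⁻¹)

With 48.1% dissolved by the asked time, this flask's target share is 13.7%. Intermediate A goes on to intermediate B with a constant of 0.021 min⁻¹ and to target with one of 0.0096 min⁻¹, the first being larger, so the target branch has a chance of 31.4% at that fork. At 500 min this flask holds 25.0% of target and 20.2% of self-condensation product, and target is 31.3% of what is not self-condensation product.

Read at 3.0 h, the same flask holds 0% solid and 8.22% starting material, so the share gives 14.7% of target. The computed value is 20.7%.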